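**Retrosynthetic overview**
- Ring A is numbered C1 (butyryl), C2 (O), C3 (CMe2), C4 (O), C5 (bridging CH2), C6 (O). The strategy rests on C3: a quaternary dimethyl carbon between the oxygenated C2 and C4 makes ring A a 6,6-dimethylcyclohexa-2,4-dienone that cannot become a phenol.
- Key disconnection: bonds C4–C5, C6–C1 and C3–C4 of ring A, leading back to 3-ethoxy-4,4-dimethylcyclobutenone and a benzyl-substituted triisopropylsiloxyalkyne that carries ring B (cyclobutenone opening, (2+2) addition, second opening, 6π closure).
- Ring B is not built but dressed: 2,4,6-trihydroxybenzaldehyde is 4-O-methylated, 2,6-di-O-benzylated, extended by one carbon to the arylacetate and converted into the siloxyalkyne.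
- Endgame: hydrolysis of both enol ethers, butyrylation of C1 by O-to-C acyl transfer, hydrogenolysis, then one Friedel–Crafts butyrylation on ring B (C3' and C5' are equivalent). Ring A is the only ring formed.

Key step: step 7

Remark: the ring A triketones are written in the enol tautomer used in the target SMILES; the other enol forms are the same compounds.

**Route**

Step 1
Reactants: 1 isobutyryl chloride; 2 ethoxyacetylene
Product: 4 3-ethoxy-4,4-dimethylcyclobut-2-en-1-one, via dimethylketene 3 (not isolated)
Conditions: Et3N, Et2O, 0 °C → reflux; 2 in excess, 1 added slowly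
Reagents that add atoms: none
Why: Dehydrochlorination of the acid chloride gives dimethylketene, which should add to the ynol ether in the usual regioselective ketene–alkyne (2+2) cycloaddition (ketene carbonyl carbon to the unsubstituted alkyne carbon) to give the 3-alkoxycyclobutenone.

Step 2
Reactants: 5 2,4,6-trihydroxybenzaldehyde
Product: 6 2,6-dihydroxy-4-methoxybenzaldehyde
Conditions: MeI (1.0 equiv), K2CO3 (1.0 equiv), acetone, 0 °C → rt
Reagents that add atoms: iodomethane, CI
Why: Williamson etherification in which the 4-OH, para to the formyl group, most acidic and not chelated or shielded by the carbonyl, should be methylated before the two ortho hydroxyls when only one equivalent of base and electrophile is offered.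

Step 3
Reactants: 6 2,6-dihydroxy-4-methoxybenzaldehyde
Product: 7 2,6-bis(benzyloxy)-4-methoxybenzaldehyde
Conditions: BnBr (2.4 equiv), K2CO3, DMF, 60 °C
Reagents that add atoms: benzyl bromide, BrCc1ccccc1
Why: Williamson etherification of the two chelated phenols under forcing conditions; the benzyl ethers tolerate the later base, heat and aqueous acid and leave by hydrogenolysis.

Step 4
Reactants: 7 2,6-bis(benzyloxy)-4-methoxybenzaldehyde
Product: 8 1,3-bis(benzyloxy)-5-methoxy-2-[2-(methylsulfanyl)-2-(methylsulfinyl)ethenyl]benzene (racemic at sulfur; alkene geometry of no consequence)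
Conditions: CH3S(O)CH2SCH3, benzyltrimethylammonium hydroxide (40% in MeOH, cat.), THF, reflux
Reagents that add atoms: methyl (methylsulfinyl)methyl sulfide, CSCS(C)=O
Why: Knoevenagel-type condensation of the doubly sulfur-activated methylene with the aldehyde, the first half of the one-carbon homologation of aryl aldehydes to arylacetates, chosen because it forms no benzylic cation or halide that the very nucleophilic ring would attack.

Step 5
Reactants: 8 the ketene dithioacetal S-oxide
Product: 9 ethyl 2-[2,6-bis(benzyloxy)-4-methoxyphenyl]acetate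
Conditions: dry HCl, EtOH, rt → 40 °C
Reagents that add atoms: ethanol, CCO
Why: Acid ethanolysis of the ketene dithioacetal S-oxide (protonation at the benzylic carbon, Pummerer-type transfer of the sulfoxide oxygen to carbon, loss of dimethyl disulfide) should give the arylacetic ester while aryl benzyl ethers survive alcoholic HCl.

Step 6
Reactants: 9 ethyl 2-[2,6-bis(benzyloxy)-4-methoxyphenyl]acetate
Product: 12 [3-[2,6-bis(benzyloxy)-4-methoxyphenyl]prop-1-yn-1-yl]oxy-triisopropylsilane, via dibromomethyl ketone lithium enolate 10 (not isolated), via lithium ynolate 11 (not isolated)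
Conditions: CH2Br2, lithium 2,2,6,6-tetramethylpiperidide, THF, −78 °C; LiN(SiMe3)2; n-BuLi, −78 → 0 °C; iPr3SiCl, −78 °C → rt
Reagents that add atoms: dibromomethane, BrCBr; chlorotriisopropylsilane, CC(C)[Si](Cl)(C(C)C)C(C)C
Why: Kowalski ynolate formation, in which dibromomethyllithium adds to the ester to give enolate 10, bromine–lithium exchange and 1,2-shift of the arylmethyl group give ynolate 11, and the bulky silyl chloride traps it on oxygen, as in the standard preparation of siloxyalkynes; the 2,6-dialkoxy groups twist the arylacetate enolate out of conjugation, so addition should outrun deprotonation.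

Step 7
Reactants: 4 3-ethoxy-4,4-dimethylcyclobut-2-en-1-one; 12 the siloxyalkyne
Product: 16 2-[[2,6-bis(benzyloxy)-4-methoxyphenyl]methyl]-5-ethoxy-6,6-dimethyl-3-(triisopropylsilyloxy)cyclohexa-2,4-dien-1-one, via vinylketene 13 (not isolated), via alkenylcyclobutenone adduct 14 (not isolated), via dienylketene 15 (not isolated)
Conditions: toluene (about 1 M in 12), 100–110 °C, sealed tube, Ar; 4 (1.5 equiv) added in portions
Reagents that add atoms: none
Why: Proposed new method: heating should open cyclobutenone 4 by 4π electrocyclic cleavage of its C(=O)–CMe2 bond to vinylketene 13, whose ketene C=C adds (2+2) to the polarised siloxyalkyne to give the 4-alkenylcyclobutenone 14, and a second 4π opening then gives dienylketene 15. The closest known reaction type is the Danheiser annulation of cyclobutenones with siloxyalkynes, which ends in a phenol only because its dienone can tautomerise, together with the thermal recyclisation of dienylketenes to 6,6-disubstituted cyclohexa-2,4-dienones. Ring A closes by thermal 6π electrocyclisation (disrotatory, six-membered) of the ketene carbon onto the dimethylated terminus, which re-forms C3–C4 after C4–C5 and C6–C1 were made in the (2+2) event. No stereocentre is created, because the only sp3 ring carbon carries two methyl groups. The one selectivity needed is the (2+2) regiochemistry, and the polarisation of the partners secures it: the alkyne carbon β to the silyloxy group, which bears the arylmethyl group, is the nucleophilic one and bonds to the electrophilic ketene carbonyl carbon, placing the bridge carbon at C5 beside the ring carbonyl and the silyloxy group at C6. The quaternary C3 blocks enolisation to a phenol, so the dienone with oxygen on C2, C4 and C6 should persist.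

Step 8
Reactants: 16 the silyloxy ethoxy dienone
Product: 18 2-[[2,6-bis(benzyloxy)-4-methoxyphenyl]methyl]-3,5-dihydroxy-4,4-dimethylcyclohexa-2,5-dien-1-one, via ethyl enol ether 17 (not isolated)
Conditions: 2 M aq HCl, THF, rt → 45 °C
Reagents that add atoms: water, O
Why: Acid hydrolysis, in which the vinylogous silyl ester is cleaved first and the remaining vinylogous ethyl ester then undergoes addition–elimination with water, while aryl benzyl and methyl ethers are inert to dilute aqueous acid.

Step 9
Reactants: 18 the C-benzylated filicinic acid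
Product: 20 2-[[2,6-bis(benzyloxy)-4-methoxyphenyl]methyl]-6-butanoyl-3,5-dihydroxy-4,4-dimethylcyclohexa-2,5-dien-1-one, via enol butanoate 19 (not isolated)
Conditions: n-PrCOCl (1.1 equiv), Et3N, CH2Cl2, 0 °C; then DMAP (0.2 equiv), rt
Reagents that add atoms: butanoyl chloride, CCCC(Cl)=O
Why: O-acylation followed by DMAP-mediated O-to-C acyl migration, the enol ester to β-triketone rearrangement used for 2-acylcyclohexane-1,3-diones, should settle on C1 because it is the only ring carbon whose acylation gives an enolisable, chelated triketone, whereas acylation at the substituted C5 is reversible.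

Step 10
Reactants: 20 the ring A butyryl compound
Product: 21 2-butanoyl-6-[(2,6-dihydroxy-4-methoxyphenyl)methyl]-3,5-dihydroxy-4,4-dimethylcyclohexa-2,5-dien-1-one
Conditions: H2 (1 atm), Pd/C (10% Pd on carbon), EtOAc, rt
Reagents that add atoms: none
Why: Hydrogenolysis of the two aryl benzyl ethers under neutral conditions, to which the chelated enolised triketone and the aryl methyl ether are inert and which is run before any aryl ketone is present on ring B.

Step 11
Reactants: 21 the debenzylated compound
Product: 22 2-butanoyl-6-[(3-butanoyl-2,6-dihydroxy-4-methoxyphenyl)methyl]-3,5-dihydroxy-4,4-dimethylcyclohexa-2,5-dien-1-one (target, CNP0191862.0)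
Conditions: n-PrCOCl (1.1 equiv), AlCl3 (4 equiv), CH2Cl2/PhNO2, 0 °C → rt; cold 1 M aq HCl
Reagents that add atoms: butanoyl chloride, CCCC(Cl)=O
Why: Friedel–Crafts acylation of a phloroglucinol monomethyl ether whose two free positions C3' and C5' are equivalent by symmetry, while ring A has no free carbon left and the first acyl group deactivates ring B against a second.

**Compound list**
1 | isobutyryl chloride | CC(C)C(Cl)=O | starting material
2 | ethoxyacetylene | CCOC#C | starting material
3 | dimethylketene | CC(C)=C=O | intermediate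
4 | 3-ethoxy-4,4-dimethylcyclobut-2-en-1-one | CCOC1=CC(=O)C1(C)C | intermediate
5 | 2,4,6-trihydroxybenzaldehyde | O=Cc1c(O)cc(O)cc1O | starting material
6 | 2,6-dihydroxy-4-methoxybenzaldehyde | COc1cc(O)c(C=O)c(O)c1 | intermediate
7 | 2,6-bis(benzyloxy)-4-methoxybenzaldehyde | COc1cc(OCc2ccccc2)c(C=O)c(OCc2ccccc2)c1 | intermediate
8 | 1,3-bis(benzyloxy)-5-methoxy-2-[2-(methylsulfanyl)-2-(methylsulfinyl)ethenyl]benzene (racemic at sulfur) | CSC(=Cc1c(OCc2ccccc2)cc(OC)cc1OCc1ccccc1)S(C)=O | intermediate
9 | ethyl 2-[2,6-bis(benzyloxy)-4-methoxyphenyl]acetate | CCOC(=O)Cc1c(OCc2ccccc2)cc(OC)cc1OCc1ccccc1 | intermediate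
10 | lithium 3-[2,6-bis(benzyloxy)-4-methoxyphenyl]-1,1-dibromoprop-1-en-2-olate | [Li+].[O-]C(Cc1c(OCc2ccccc2)cc(OC)cc1OCc1ccccc1)=C(Br)Br | intermediate
11 | lithium 3-[2,6-bis(benzyloxy)-4-methoxyphenyl]prop-1-yn-1-olate | [Li+].[O-]C#CCc1c(OCc2ccccc2)cc(OC)cc1OCc1ccccc1 | intermediate
12 | [3-[2,6-bis(benzyloxy)-4-methoxyphenyl]prop-1-yn-1-yl]oxy-triisopropylsilane | CC(C)[Si](C(C)C)(C(C)C)OC#CCc1c(OCc2ccccc2)cc(OC)cc1OCc1ccccc1 | intermediate
13 | 3-ethoxy-4-methylpenta-1,3-dien-1-one (vinylketene) | CCOC(C=C=O)=C(C)C | intermediate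
14 | 2-[[2,6-bis(benzyloxy)-4-methoxyphenyl]methyl]-4-(1-ethoxy-2-methylprop-1-en-1-yl)-3-(triisopropylsilyloxy)cyclobut-2-en-1-one (racemic) | CCOC(=C(C)C)C1C(=O)C(Cc2c(OCc3ccccc3)cc(OC)cc2OCc2ccccc2)=C1O[Si](C(C)C)(C(C)C)C(C)C | intermediate
15 | (3E)-2-[[2,6-bis(benzyloxy)-4-methoxyphenyl]methyl]-5-ethoxy-6-methyl-3-(triisopropylsilyloxy)hepta-1,3,5-trien-1-one (ketene carbon chain and ethoxyalkenyl group cis) | O=C=C(Cc1c(OCc2ccccc2)cc(OC)cc1OCc1ccccc1)/C(O[Si](C(C)C)(C(C)C)C(C)C)=C\C(OCC)=C(C)C | intermediate
16 | 2-[[2,6-bis(benzyloxy)-4-methoxyphenyl]methyl]-5-ethoxy-6,6-dimethyl-3-(triisopropylsilyloxy)cyclohexa-2,4-dien-1-one | CCOC1=CC(O[Si](C(C)C)(C(C)C)C(C)C)=C(Cc2c(OCc3ccccc3)cc(OC)cc2OCc2ccccc2)C(=O)C1(C)C | intermediate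
17 | 2-[[2,6-bis(benzyloxy)-4-methoxyphenyl]methyl]-5-ethoxy-3-hydroxy-6,6-dimethylcyclohexa-2,4-dien-1-one | CCOC1=CC(O)=C(Cc2c(OCc3ccccc3)cc(OC)cc2OCc2ccccc2)C(=O)C1(C)C | intermediate
18 | 2-[[2,6-bis(benzyloxy)-4-methoxyphenyl]methyl]-3,5-dihydroxy-4,4-dimethylcyclohexa-2,5-dien-1-one | CC1(C)C(O)=CC(=O)C(Cc2c(OCc3ccccc3)cc(OC)cc2OCc2ccccc2)=C1O | intermediate
19 | 4-[[2,6-bis(benzyloxy)-4-methoxyphenyl]methyl]-5-hydroxy-6,6-dimethyl-3-oxocyclohexa-1,4-dien-1-yl butanoate (one enol ester regioisomer drawn) | CCCC(=O)OC1=CC(=O)C(Cc2c(OCc3ccccc3)cc(OC)cc2OCc2ccccc2)=C(O)C1(C)C | intermediate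
20 | 2-[[2,6-bis(benzyloxy)-4-methoxyphenyl]methyl]-6-butanoyl-3,5-dihydroxy-4,4-dimethylcyclohexa-2,5-dien-1-one | CCCC(=O)C1=C(O)C(C)(C)C(O)=C(Cc2c(OCc3ccccc3)cc(OC)cc2OCc2ccccc2)C1=O | intermediate
21 | 2-butanoyl-6-[(2,6-dihydroxy-4-methoxyphenyl)methyl]-3,5-dihydroxy-4,4-dimethylcyclohexa-2,5-dien-1-one | CCCC(=O)C1=C(O)C(C)(C)C(O)=C(Cc2c(O)cc(OC)cc2O)C1=O | intermediate
22 | 2-butanoyl-6-[(3-butanoyl-2,6-dihydroxy-4-methoxyphenyl)methyl]-3,5-dihydroxy-4,4-dimethylcyclohexa-2,5-dien-1-one | CCCC(=O)C1=C(O)C(C)(C)C(O)=C(Cc2c(O)cc(OC)c(C(=O)CCC)c2O)C1=O | target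

**Step count**
Total: 11 steps. Longest linear sequence: 10 steps (5 → 22, steps 2–11).

**Steps most likely to fail**

Step 7. The vinylketene may be lost by a 1,5-hydrogen shift from its cis methyl group or by self-addition before it meets the alkyne. The alkenylcyclobutenone may also resist the second ring opening, which requires the bulky alkenyl group to turn inward, and the siloxyalkyne may rearrange thermally to a silylketene. The fallback uses known chemistry and brings ring A in preformed. It sets out from aldehyde 7. Phloroglucinol would be C-acylated with butanoyl chloride and AlCl3 to 1-(2,4,6-trihydroxyphenyl)butan-1-one F1, and this would be geminally C-methylated (MeI, NaOMe, MeOH) to 2-butanoyl-3,5-dihydroxy-4,4-dimethylcyclohexa-2,5-dien-1-one F2 (butyrylfilicinic acid). F2 and 7 would then be joined by three-component reductive alkylation (L-proline cat., Hantzsch ester, CH2Cl2, rt; Knoevenagel condensation followed by conjugate hydride transfer). This would give 20 directly, where the route is rejoined before step 10.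

Step 6. The carbenoid may deprotonate the arylacetate instead of adding to it, and the excess butyllithium may lithiate the ring or the benzylic positions of the benzyl ethers. The fallback reaches the same ynolate by oxidising an acetylide and sets out from ester 9. Reduction with iBu2AlH (CH2Cl2, −78 °C) would give 2-[2,6-bis(benzyloxy)-4-methoxyphenyl]acetaldehyde F3. Homologation with dimethyl (1-diazo-2-oxopropyl)phosphonate (K2CO3, MeOH) would give 1,3-bis(benzyloxy)-5-methoxy-2-(prop-2-yn-1-yl)benzene F4. Deprotonation with LiN(SiMe3)2 and oxidation of the acetylide with LiOOtBu (THF, −78 → 0 °C) would give ynolate 11, which iPr3SiCl would trap to return to the route at 12.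

Step 11. Under the aluminium Lewis acid the methylene bridge may be scrambled by fragmentation and recombination of the two rings. O-acylation, cyclodehydration of a ring B phenol onto a ring A carbonyl, or cleavage of the methyl ether may also compete. The fallback replaces the acylium electrophile by a nitrile and sets out from 21. Houben–Hoesch reaction with butyronitrile (ZnCl2, HCl gas, Et2O, 0 °C) would give 1-[3-[(3-butanoyl-2,4-dihydroxy-5,5-dimethyl-6-oxocyclohexa-1,3-dien-1-yl)methyl]-2,4-dihydroxy-6-methoxyphenyl]butan-1-iminium chloride F5. This reaction is strictly mono-selective and does not O-acylate. Warming F5 in water would hydrolyse it to the target 22.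

**Further compounds**
F1 | step 7 | 1-(2,4,6-trihydroxyphenyl)butan-1-one | CCCC(=O)c1c(O)cc(O)cc1O
F2 | step 7 | 2-butanoyl-3,5-dihydroxy-4,4-dimethylcyclohexa-2,5-dien-1-one | CCCC(=O)C1=C(O)C(C)(C)C(O)=CC1=O
F3 | step 6 | 2-[2,6-bis(benzyloxy)-4-methoxyphenyl]acetaldehyde | O=CCc1c(OCc2ccccc2)cc(OC)cc1OCc1ccccc1
F4 | step 6 | 1,3-bis(benzyloxy)-5-methoxy-2-(prop-2-yn-1-yl)benzene | C#CCc1c(OCc2ccccc2)cc(OC)cc1OCc1ccccc1
F5 | step 11 | 1-[3-[(3-butanoyl-2,4-dihydroxy-5,5-dimethyl-6-oxocyclohexa-1,3-dien-1-yl)methyl]-2,4-dihydroxy-6-methoxyphenyl]butan-1-iminium chloride | CCCC(=O)C1=C(O)C(C)(C)C(O)=C(Cc2c(O)cc(OC)c(C(=[NH2+])CCC)c2O)C1=O.[Cl-]
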